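The reading at 8.0 h was what I had to reach, so I reckoned how much free monomer each flask would have lost by then and treated the part of that loss not found in chains as a small correction.

in all of them: free monomer 0.010 M

| run | initiator | temperature | remark | time |
|---|---|---|---|---|
| winter | 0.2 mol% | 65 °C | run made earlier |  |
| autumn | 0.82 mol% | 98 °C | run made earlier |  |
| north | 0.41 mol% | 110 °C |  | 8.0 h |
| north-west | 0.41 mol% | 80 °C |  | 8.0 h |
| east | 0.41 mol% | 50 °C |  | 8.0 h |

- the best flask by amount of monomer in chains, in percent of the free monomer charged; "all alike" if 1.5 percentage points covers them all (north / north-west / east / all alike)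
- amount of monomer in chains at the end, in percent of the free monomer charged, north
- amount of monomer in chains at the end, in percent of the free monomer charged, north-west
- amount of monomer in chains at the end, in percent of the free monomer charged, east

- on the list of suspects stand: initiator -> 2 initiating radical; free monomer + initiating radical -> growing radical + monomer in chains; free monomer + growing radical -> monomer in chains + growing radical; 2 growing radical -> dead chain; free monomer <-> dormant form; monomer in chains <-> isomer of the product

- winter (time / h: monomer in chains / %, free monomer / %): 8.00: 14, 90; 15.0: 17, 82; 25.0: 27, 73; 30.0: 32, 65; 40.0: 37, 55; 50.0: 42, 51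
- autumn (time / h: monomer in chains / %, free monomer / %): 0.833: 29, 61; 1.33: 46, 52; 2.00: 55, 37; 4.00: 74, 10; 5.00: 74, 9; 10.0: 81, 4

(standard deviation of a reading: 2 percentage points)

I read one row from each table. The loss constant k, a pseudo-first-order constant defined as the logarithm of charged over remaining free monomer divided by the time, came to 0.0135 h⁻¹ from the last winter row and 0.497 h⁻¹ from the autumn row at 2.00 h, in the middle of the fall. Setting the columns against each other, chains held less than the free monomer lost in the winter row and in the autumn row, and pooling the rows gave the side share φ, the part of the lost free monomer not found in chains, as 13.4%.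

These runs differ in loading and temperature, so I assumed that k goes with the square root of the loading, which left a temperature factor of 18.2 between them. Taking ln k as straight in temperature, I obtained the loss constant of north-west, k = 0.0722 h⁻¹. So I expected north-west to keep 56.1% free monomer and hold 38.0% in chains. Extending the line below the temperatures of both runs, I reckoned 3.50% in chains for east. Extending it above them, I reckoned k = 1.01 h⁻¹ for north, and its product with the time, far larger than one, put the answer for north on a correction I could not call small, so I ranked north first without a figure.

The forecast named north best, with 73% (60% to 82%) for north, 45% for north-west and 3% for east, saying: “The autumn run stalls late, which suggests initiator burnout”.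

The flasks gave 63.0% in north, 41.5% in north-west and 2.86% in east, so north came first.

    initiator → 2 initiating radical (k = 3.60 × 10⁻⁵ s⁻¹, Ea = 123 kJ mol⁻¹)
    free monomer + initiating radical → growing radical + monomer in chains (k = 5.20 × 10⁵ M⁻¹ s⁻¹, Ea = 14.0 kJ mol⁻¹)
    free monomer + growing radical → monomer in chains + growing radical, rate k3*[growing radical]*[free monomer] (k = 19000 M⁻¹ s⁻¹, Ea = 47.0 kJ mol⁻¹)
    2 growing radical → dead chain (k = 9.00 × 10⁶ M⁻¹ s⁻¹, Ea = 29.0 kJ mol⁻¹)
    free monomer ⇌ dormant form (K = 1.80, k = 7.80 × 10⁻⁵ s⁻¹, Ea = 129 kJ mol⁻¹, ΔH = −5.00 kJ mol⁻¹)
    monomer in chains ⇌ isomer of the product (K = 1.60, k = 1.50 × 10⁻⁵ s⁻¹, Ea = 125 kJ mol⁻¹, ΔH = −75.0 kJ mol⁻¹)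
    (constants at 110 °C)

North-west held 52.9% free monomer against my 56.1%, and 41.5% in chains against my 38.0%. Carried to the neighbouring flask, north-west stopped at 3.0 h, the same k and φ gave 80.5% free monomer and 16.9% in chains, and that flask held 78.7% free monomer and 18.9% in chains.

The data are calculated for substances that don't exist.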